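## The problem

6-Methoxyaromadendrin 3-O-acetate (20) is a 2,3-dihydroflavonol: a chroman-4-one in which the benzo ring A is fused to the pyranone ring C (O1, C2, C3, C4, C4a, C8a), with the 4-hydroxyphenyl ring B on C2. It has two adjacent stereocentres, C2 (R, benzylic and bonded to O1) and C3 (R, α to the ketone and carrying the acetate), in a trans relationship. Only C2 has to be set absolutely. Once it is fixed it can control C3, because a reagent reaching the C3=C4 enol face anti to the aryl group gives the trans isomer, which is also the more stable diequatorial one. Ring A carries O1, 5-OH, 6-OMe and 7-OH, so the oxygen that becomes O1 must be told apart from the two hydroxyl groups flanking the methoxy group. The compound is fragile towards base. Deprotonation at C3 allows β-elimination of the O1 phenoxide (retro-oxa-Michael), which erases C2. A 4'-phenoxide can open the O1–C2 bond as a quinone methide. The acetate next to the ketone is easily lost or epimerised. The feature that invites a C–H insertion is the C2–C3 bond: it joins the ketone α-carbon to a carbon that, in the ring-opened form, is the methylene of an aryl benzyl ether. Its C–H bonds are activated by O1 and by ring B, and they lie six atoms from C3 with O1 as the fifth atom, so no five-membered C–H insertion can compete.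

## Retrosynthesis

**Protecting groups and the acetate (20 from 19 from 18).** Three O–Si bonds and the acetate C–O bond are cut. The phenols are carried as triisopropylsilyl ethers: a methyl ether could not be removed beside 6-OMe, and a benzyl ether on O5 would place a second benzylic ether C–H six atoms from the carbenoid carbon. Silyl ethers offer no such bond and leave together under buffered fluoride. The acetate is put on alcohol 18 while all phenols are masked, so only the 3-OH can be acylated. The forward steps must be mild enough to leave the α-acetoxy ketone untouched.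

**The C3–O bond (18 from 16 from 15).** The C3 oxygen is removed to give flavanone 15, by way of its silyl enol ether 16. Installing it after ring closure is preferred to carrying it through the ring-forming step, because the carbenoid carbon must stay unsubstituted and the ring-bound aryl group at C2 then dictates the face of oxidation. The precursor has one stereocentre instead of two. The forward oxidation must form the enol derivative without opening ring C.

**The C2–C3 bond (15 from 14).** Cutting C2–C3 gives the achiral open diazoketone 14. The neighbouring cuts are weaker for this target: closing O1–C2 by oxa-Michael addition is reversible and prone to racemisation, and closing C4–C4a needs acidic acylation with both stereocentres already at risk. The C2–C3 cut removes the ring and the stereocentre at once. The forward reaction must prefer C–H insertion over attack on the O1 lone pair and must select one of the two enantiotopic benzylic hydrogens.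

**The diazo group and the C4–C4a bond (14 from 12, 12 from 9 and 10, 9 from 8).** The diazo group is traced back to the methyl ketone 12 by diazo transfer. The acetyl group is cut at C4–C4a to aryl bromide 9 and N-methoxy-N-methylacetamide (10), and the bromine is removed to give ether 8. Electrophilic acylation of 8 is excluded by its silyl ethers and its acid-labile benzyl ether, whereas halogen–lithium exchange is compatible with both. The two free positions of ring A in 8 are equivalent, so bromination has no regiochemical issue.

**The O1–C2 ether bond (8 from 4 and 7).** The ether bond is cut to phenol 4 and benzylic alcohol 7, two fragments of similar size. A neutral etherification is asked for, since a phenoxide beside aryl silyl ethers could shuttle silyl groups.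

**The C8a–O bond and the ring B piece (4 from 2 from 1, 7 from 6 from 5).** Phenol 4 is traced to 2-methoxyresorcinol (1) through its bis-silyl ether 2 by C–H borylation and oxidation. Only the C–H bond para to the methoxy group has no ortho substituent, so steric control alone differentiates O1 from O5 and O7, and no selective protection is needed. Alcohol 7 comes from 4-hydroxybenzaldehyde (5) via aldehyde 6. Starting from the aldehyde avoids competition between a phenolic and a benzylic hydroxyl group.

## Roads not taken

**Alternative 1:** Ring A is cut at C4a–C5 and C8–C8a and built last by a Diels–Alder benzannulation. The dienophile would be (2R,3R)-2-[4-(benzyloxy)phenyl]-5-bromo-4-oxo-3,4-dihydro-2H-pyran-3-yl acetate A2, and the diene 1,2-dimethoxy-1,3-bis(trimethylsilyloxy)buta-1,3-diene A3. The methylene terminus of A3 would add to the β-carbon of the bromo-enone (future C8a) and the ketene acetal terminus to the brominated carbon (future C4a). Loss of hydrogen bromide and methanol would aromatise the new ring and give 4'-O-benzyl-6-methoxyaromadendrin 3-O-acetate A1, which needs only hydrogenolysis.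
- Merits: the ring A pattern is fixed by the diene, the ring A phenols never need protection, and there is no phenol differentiation problem.
- Weak points: A2 is a fragile chiral building block. It has two stereocentres flanking a ketone and can aromatise to a 4-pyranone by loss of acetic acid. Its double bond is that of a vinylogous ester and is a poor dienophile. A3 is hindered at one terminus and hydrolytically labile. The heat or Lewis acid needed would endanger C3 and the acetate.
- Comparison: this road is shorter after its key step and avoids diazo chemistry and the insertion-versus-ylide question. The chosen plan sets against this that every intermediate up to 15 is a robust aromatic compound, that C2 is created catalytically from an achiral precursor, and that the labile α-acetoxy ketone appears only at the end.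

**Alternative 2:** Ring C is cut at O1–C2 and C3–C4 and formed by a hetero-Diels–Alder reaction. A chiral phosphoric acid would dehydrate 3,5-bis(benzyloxy)-2-(hydroxymethyl)-4-methoxyphenol A5 to its ortho-quinone methide A6. This would add (E)-2-[4-(benzyloxy)phenyl]ethenyl acetate A7 to give (2R,3S)-5,7-bis(benzyloxy)-2-[4-(benzyloxy)phenyl]-6-methoxychroman-3-yl acetate A4. The alkene geometry would become the 2,3-trans relationship and the catalyst would choose the face.
- Merits: two bonds, the ring and both stereocentres arise in one catalytic, convergent step, and the acetate arrives with the alkene.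
- Weak points: A4 is a flavan, so the C4 ketone must be introduced afterwards by benzylic oxidation in a molecule with three benzyl ethers and the C2–H bond. The regiochemistry is not secured, because the acetoxy group and the aryl group of A7 polarise the alkene in opposite senses and only the aryl-directed mode gives the 2-aryl-3-acetoxy pattern. A5 costs as much as phenol 4 plus a one-carbon homologation.
- Comparison: in stereochemical economy this road is better than the chosen plan, which needs one catalyst-controlled step for C2 and a separate substrate-controlled oxidation for C3. The chosen plan sets against this that C4 is at the ketone level from the start, that the site of C–C bond formation is unambiguous, and that the endgame is a fluoride treatment and not an oxidation followed by hydrogenolysis.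

**Alternative 3:** Ring C is cut at C4–C4a and closed by Friedel–Crafts acylation. (2R,3R)-2-Acetoxy-3-[3,5-bis(benzyloxy)-4-methoxyphenoxy]-3-[4-(benzyloxycarbonyloxy)phenyl]propanoic acid A9, activated in the flask with trifluoroacetic anhydride, would acylate the carbon ortho to the ether oxygen. This would give 5,7-di-O-benzyl-4'-O-benzyloxycarbonyl-6-methoxyaromadendrin 3-O-acetate A8, and one hydrogenolysis would complete the synthesis.
- Merits: the aryl ether is symmetric, so both ortho positions are equivalent and strongly activated. Both stereocentres exist before ring closure and could come from a reliable asymmetric alkene oxidation.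
- Weak points: the acylating species is an α-acetoxy acyl cation equivalent, which is destabilised, open to capture by the neighbouring acetate and to ketene formation, and so puts C3 at risk. The benzylic C–O bond to the electron-rich aryloxy group can ionise in strong acid, which is the reason for the carbonate on ring B, and this would destroy C2. Making the secondary benzylic aryl ether of A9 with clean stereochemistry next to an ester, where β-elimination competes, is an unsolved step of its own.
- Comparison: this road is as good as or better than the chosen plan in the certainty of its absolute configuration and in the length of its endgame. The chosen plan sets against this a neutral ring closure in which no existing stereocentre can be lost, an achiral precursor made from three simple building blocks, and late introduction of the acetate.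

Key step: step 9

**Assumptions.**
- The sense of asymmetric induction of Rh2(PTTL)4, dirhodium tetrakis[N-phthaloyl-tert-leucinate], in the 1,6-insertion of step 9 cannot be deduced with certainty. The catalyst is used as the enantiomer that delivers the (2S)-flavanone 15.
- Flavonoid numbering (O1, C2, C3, C4, C4a, C5 to C8, C8a, ring B primed) is used for all intermediates, including the open-chain ones.

## Route

Step 1
Reactants: 1 2-methoxybenzene-1,3-diol (2-methoxyresorcinol)
Product: 2 2-methoxy-1,3-bis(triisopropylsilyloxy)benzene
Conditions: i-Pr3SiCl, imidazole, DMF, rt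
Reagents that add atoms: chlorotriisopropylsilane, CC(C)[Si](Cl)(C(C)C)C(C)C
Why: Standard silylation of phenols with a silyl chloride and imidazole; the triisopropylsilyl ethers should tolerate the organolithium, enolate and carbenoid chemistry ahead and carry no C–H bond within reach of the later carbenoid.

Step 2
Reactants: 2 2-methoxy-1,3-bis(triisopropylsilyloxy)benzene
Product: 4 4-methoxy-3,5-bis(triisopropylsilyloxy)phenol, via aryl pinacol boronate 3 (not isolated)
Conditions: [Ir(OMe)(cod)]2 (1.5 mol%), 4,4'-di-tert-butyl-2,2'-bipyridine (3 mol%), B2pin2 (1.0 equiv), THF, 80 °C; then NaBO3·4H2O, THF/H2O, rt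
Reagents that add atoms: bis(pinacolato)diboron, CC1(C)OB(OC1(C)C)B1OC(C)(C)C(C)(C)O1 (its boryl group is carried by 3 only); sodium perborate, [Na+].[O-]OB=O (source of the phenol oxygen)
Why: Iridium-catalysed aromatic C–H borylation is sterically controlled and should take place only at the one C–H bond with no ortho substituent, para to the methoxy group; ipso-hydroxylation of the aryl boronate with perborate then gives the phenol whose oxygen becomes O1.

Step 3
Reactants: 5 4-hydroxybenzaldehyde
Product: 6 4-(triisopropylsilyloxy)benzaldehyde
Conditions: i-Pr3SiCl, imidazole, DMF, rt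
Reagents that add atoms: chlorotriisopropylsilane, CC(C)[Si](Cl)(C(C)C)C(C)C
Why: Phenol silylation; beginning with the aldehyde avoids any competition between a phenolic and a benzylic hydroxyl group.

Step 4
Reactants: 6 4-(triisopropylsilyloxy)benzaldehyde
Product: 7 [4-(triisopropylsilyloxy)phenyl]methanol
Conditions: NaBH4, MeOH, 0 °C
Reagents that add atoms: none
Why: Borohydride reduction of an aromatic aldehyde; the aryl silyl ether is stable to NaBH4 in methanol at 0 °C.

Step 5
Reactants: 4 4-methoxy-3,5-bis(triisopropylsilyloxy)phenol; 7 [4-(triisopropylsilyloxy)phenyl]methanol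
Product: 8 2-methoxy-1,3-bis(triisopropylsilyloxy)-5-[[4-(triisopropylsilyloxy)phenyl]methoxy]benzene
Conditions: PPh3, diisopropyl azodicarboxylate, THF, 0 °C to rt
Reagents that add atoms: none
Why: Mitsunobu etherification of an unhindered phenol with a primary benzylic alcohol forms the O1–C2 bond under neutral conditions, so no free phenoxide is present that could move silyl groups between oxygen atoms.

Step 6
Reactants: 8 2-methoxy-1,3-bis(triisopropylsilyloxy)-5-[[4-(triisopropylsilyloxy)phenyl]methoxy]benzene
Product: 9 2-bromo-4-methoxy-3,5-bis(triisopropylsilyloxy)-1-[[4-(triisopropylsilyloxy)phenyl]methoxy]benzene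
Conditions: N-bromosuccinimide (1.0 equiv), MeCN, −20 to 0 °C
Reagents that add atoms: N-bromosuccinimide, O=C1CCC(=O)N1Br
Why: Electrophilic aromatic bromination; the two free positions of ring A are equivalent and each is ortho or para to three oxygen substituents, so ring A should react far faster than the mono-oxygenated ring B, and one equivalent at low temperature should stop at the monobromide.

Step 7
Reactants: 9 2-bromo-4-methoxy-3,5-bis(triisopropylsilyloxy)-1-[[4-(triisopropylsilyloxy)phenyl]methoxy]benzene; 10 N-methoxy-N-methylacetamide
Product: 12 1-[3-methoxy-2,4-bis(triisopropylsilyloxy)-6-[[4-(triisopropylsilyloxy)phenyl]methoxy]phenyl]ethanone, via aryllithium 11 (not isolated)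
Conditions: n-BuLi, THF, −78 °C; then 10, −78 to 0 °C; aq. NH4Cl
Reagents that add atoms: none
Why: Bromine–lithium exchange is faster than benzylic deprotonation at −78 °C, the bulky triisopropylsilyl group suppresses oxygen-to-carbon silyl migration in the ortho-lithiated silyl ether, and the Weinreb amide stops at the ketone through its chelated tetrahedral adduct.

Step 8
Reactants: 12 1-[3-methoxy-2,4-bis(triisopropylsilyloxy)-6-[[4-(triisopropylsilyloxy)phenyl]methoxy]phenyl]ethanone
Product: 14 2-diazo-1-[3-methoxy-2,4-bis(triisopropylsilyloxy)-6-[[4-(triisopropylsilyloxy)phenyl]methoxy]phenyl]ethanone, via trifluoroacetyl ketone 13 (not isolated)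
Conditions: LiN(SiMe3)2, THF, −78 °C; CF3CO2CH2CF3; aq. NH4Cl; then MeSO2N3, Et3N, H2O, MeCN, rt
Reagents that add atoms: 2,2,2-trifluoroethyl trifluoroacetate, O=C(OCC(F)(F)F)C(F)(F)F (its trifluoroacetyl group is carried by 13 only); methanesulfonyl azide, CS(=O)(=O)N=[N+]=[N-] (source of the two diazo nitrogens)
Why: Detrifluoroacetylative diazo transfer: Claisen-type trifluoroacetylation of the lithium enolate activates the methyl ketone, and the sulfonyl azide then transfers N2 with loss of the trifluoroacetyl group as its N-sulfonyl amide; aryl methyl ketones are standard substrates.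

Step 9
Reactants: 14 2-diazo-1-[3-methoxy-2,4-bis(triisopropylsilyloxy)-6-[[4-(triisopropylsilyloxy)phenyl]methoxy]phenyl]ethanone
Product: 15 (2S)-6-methoxy-5,7-bis(triisopropylsilyloxy)-2-[4-(triisopropylsilyloxy)phenyl]chroman-4-one
Conditions: Rh2(PTTL)4 (2 mol%, enantiomer chosen for the required 2S configuration), CH2Cl2, 0 °C, slow addition of 14
Reagents that add atoms: none
Why: The dirhodium tetracarboxylate binds the diazo carbon, N2 leaves, and the electrophilic rhodium carbenoid at C3 inserts into one benzylic C2–H bond through a three-centre, hydride-transfer-like transition state that forms C2–C3 and releases the catalyst. The closest known reaction type is the dirhodium-carboxylate-catalysed intramolecular C–H insertion of 2-alkoxyaryl diazomethyl ketones next to the ether oxygen to give chroman-4-ones, with chiral carboxylate ligands for enantiocontrol. Ring C closes as a six-membered ring by 1,6-insertion (C3 as atom 1, C2 as atom 6); the usually favoured 1,5-insertion is not available because atom 5 is O1. The only new stereocentre, C2, is set by the catalyst, whose pocket of four N-phthaloyl-tert-leucinate ligands should distinguish the two enantiotopic hydrogens of the OCH2 group. The step needs chemoselectivity for C–H insertion over attack of the carbenoid on the O1 lone pair, which would give a five-membered oxonium ylide and then a [1,2]-benzyl shift. The substrate secures this through the hydridic character of the C2–H bonds (α-oxygen plus the 4-silyloxyphenyl group), the low basicity of O1 as an aryl ether oxygen ortho to an acyl group, and the absence of any other activated C–H bond within reach, since O5 and O7 carry silyl groups. Bulky carboxylate ligands and slow addition work in the same direction and suppress carbene dimerisation.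

Step 10
Reactants: 15 (2S)-6-methoxy-5,7-bis(triisopropylsilyloxy)-2-[4-(triisopropylsilyloxy)phenyl]chroman-4-one
Product: 16 (2S)-6-methoxy-5,7-bis(triisopropylsilyloxy)-2-[4-(triisopropylsilyloxy)phenyl]-4-(trimethylsilyloxy)-2H-chromene
Conditions: Me3SiOTf, Et3N, CH2Cl2, 0 °C
Reagents that add atoms: trimethylsilyl trifluoromethanesulfonate, C[Si](C)(C)OS(=O)(=O)C(F)(F)F
Why: Soft enolisation: the ketone is O-silylated and then deprotonated at C3, the only α-position with hydrogen, without a free enolate, so β-elimination of the O1 phenoxide and with it loss of the C2 configuration should be avoided.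

Step 11
Reactants: 16 (2S)-6-methoxy-5,7-bis(triisopropylsilyloxy)-2-[4-(triisopropylsilyloxy)phenyl]-4-(trimethylsilyloxy)-2H-chromene
Product: 18 (2R,3R)-3-hydroxy-6-methoxy-5,7-bis(triisopropylsilyloxy)-2-[4-(triisopropylsilyloxy)phenyl]chroman-4-one, via silyloxy epoxide 17 (not isolated)
Conditions: dimethyldioxirane (acetone), CH2Cl2, −40 to 0 °C; then citric acid, MeOH, rt
Reagents that add atoms: dimethyldioxirane, CC1(C)OO1
Why: Rubottom oxidation: the dioxirane should epoxidise the electron-rich enol ether on the face anti to the 2-aryl group, and acid-promoted opening of the silyloxy epoxide gives the α-hydroxy ketone with the 3-OH trans to the aryl group, which is also the more stable diequatorial isomer; C3 is thus set by C2 under substrate control.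

Step 12
Reactants: 18 (2R,3R)-3-hydroxy-6-methoxy-5,7-bis(triisopropylsilyloxy)-2-[4-(triisopropylsilyloxy)phenyl]chroman-4-one
Product: 19 (2R,3R)-6-methoxy-4-oxo-5,7-bis(triisopropylsilyloxy)-2-[4-(triisopropylsilyloxy)phenyl]chroman-3-yl acetate
Conditions: Ac2O, pyridine, 4-(dimethylamino)pyridine (cat.), CH2Cl2, 0 °C to rt
Reagents that add atoms: acetic anhydride, CC(=O)OC(C)=O
Why: Acylation of a secondary alcohol under nucleophilic catalysis; all phenols are silylated, so only the 3-OH can react, and the mild base should not disturb C3, where the trans isomer is favoured in any case.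

Step 13
Reactants: 19 (2R,3R)-6-methoxy-4-oxo-5,7-bis(triisopropylsilyloxy)-2-[4-(triisopropylsilyloxy)phenyl]chroman-3-yl acetate
Product: 20 6-methoxyaromadendrin 3-O-acetate, (2R,3R)-5,7-dihydroxy-2-(4-hydroxyphenyl)-6-methoxy-4-oxochroman-3-yl acetate
Conditions: Bu4NF, AcOH (1:1), THF, 0 °C to rt
Reagents that add atoms: none
Why: Fluoride cleaves aryl silyl ethers readily because phenoxides leave silicon easily; acetic acid buffers fluoride and the liberated phenoxides, so the α-acetoxy ketone should be neither deacylated nor enolised and the retro-oxa-Michael and quinone methide pathways should stay closed.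

## Compound list

1 | 2-methoxybenzene-1,3-diol (2-methoxyresorcinol) | COc1c(O)cccc1O | starting material
2 | 2-methoxy-1,3-bis(triisopropylsilyloxy)benzene | COc1c(O[Si](C(C)C)(C(C)C)C(C)C)cccc1O[Si](C(C)C)(C(C)C)C(C)C | intermediate
3 | 2-[4-methoxy-3,5-bis(triisopropylsilyloxy)phenyl]-4,4,5,5-tetramethyl-1,3,2-dioxaborolane | COc1c(O[Si](C(C)C)(C(C)C)C(C)C)cc(B2OC(C)(C)C(C)(C)O2)cc1O[Si](C(C)C)(C(C)C)C(C)C | intermediate (not isolated)
4 | 4-methoxy-3,5-bis(triisopropylsilyloxy)phenol | COc1c(O[Si](C(C)C)(C(C)C)C(C)C)cc(O)cc1O[Si](C(C)C)(C(C)C)C(C)C | intermediate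
5 | 4-hydroxybenzaldehyde | O=Cc1ccc(O)cc1 | starting material
6 | 4-(triisopropylsilyloxy)benzaldehyde | O=Cc1ccc(O[Si](C(C)C)(C(C)C)C(C)C)cc1 | intermediate
7 | [4-(triisopropylsilyloxy)phenyl]methanol | OCc1ccc(O[Si](C(C)C)(C(C)C)C(C)C)cc1 | intermediate
8 | 2-methoxy-1,3-bis(triisopropylsilyloxy)-5-[[4-(triisopropylsilyloxy)phenyl]methoxy]benzene | COc1c(O[Si](C(C)C)(C(C)C)C(C)C)cc(OCc2ccc(O[Si](C(C)C)(C(C)C)C(C)C)cc2)cc1O[Si](C(C)C)(C(C)C)C(C)C | intermediate
9 | 2-bromo-4-methoxy-3,5-bis(triisopropylsilyloxy)-1-[[4-(triisopropylsilyloxy)phenyl]methoxy]benzene | COc1c(O[Si](C(C)C)(C(C)C)C(C)C)cc(OCc2ccc(O[Si](C(C)C)(C(C)C)C(C)C)cc2)c(Br)c1O[Si](C(C)C)(C(C)C)C(C)C | intermediate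
10 | N-methoxy-N-methylacetamide | CC(=O)N(C)OC | starting material
11 | [3-methoxy-2,4-bis(triisopropylsilyloxy)-6-[[4-(triisopropylsilyloxy)phenyl]methoxy]phenyl]lithium | COc1c(O[Si](C(C)C)(C(C)C)C(C)C)cc(OCc2ccc(O[Si](C(C)C)(C(C)C)C(C)C)cc2)c([Li])c1O[Si](C(C)C)(C(C)C)C(C)C | intermediate (not isolated)
12 | 1-[3-methoxy-2,4-bis(triisopropylsilyloxy)-6-[[4-(triisopropylsilyloxy)phenyl]methoxy]phenyl]ethanone | COc1c(O[Si](C(C)C)(C(C)C)C(C)C)cc(OCc2ccc(O[Si](C(C)C)(C(C)C)C(C)C)cc2)c(C(C)=O)c1O[Si](C(C)C)(C(C)C)C(C)C | intermediate
13 | 4,4,4-trifluoro-1-[3-methoxy-2,4-bis(triisopropylsilyloxy)-6-[[4-(triisopropylsilyloxy)phenyl]methoxy]phenyl]butane-1,3-dione | COc1c(O[Si](C(C)C)(C(C)C)C(C)C)cc(OCc2ccc(O[Si](C(C)C)(C(C)C)C(C)C)cc2)c(C(=O)CC(=O)C(F)(F)F)c1O[Si](C(C)C)(C(C)C)C(C)C | intermediate (not isolated)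
14 | 2-diazo-1-[3-methoxy-2,4-bis(triisopropylsilyloxy)-6-[[4-(triisopropylsilyloxy)phenyl]methoxy]phenyl]ethanone | COc1c(O[Si](C(C)C)(C(C)C)C(C)C)cc(OCc2ccc(O[Si](C(C)C)(C(C)C)C(C)C)cc2)c(C(=O)C=[N+]=[N-])c1O[Si](C(C)C)(C(C)C)C(C)C | intermediate
15 | (2S)-6-methoxy-5,7-bis(triisopropylsilyloxy)-2-[4-(triisopropylsilyloxy)phenyl]chroman-4-one | COc1c(O[Si](C(C)C)(C(C)C)C(C)C)cc2c(c1O[Si](C(C)C)(C(C)C)C(C)C)C(=O)C[C@@H](c1ccc(O[Si](C(C)C)(C(C)C)C(C)C)cc1)O2 | intermediate
16 | (2S)-6-methoxy-5,7-bis(triisopropylsilyloxy)-2-[4-(triisopropylsilyloxy)phenyl]-4-(trimethylsilyloxy)-2H-chromene | COc1c(O[Si](C(C)C)(C(C)C)C(C)C)cc2c(c1O[Si](C(C)C)(C(C)C)C(C)C)C(O[Si](C)(C)C)=C[C@@H](c1ccc(O[Si](C(C)C)(C(C)C)C(C)C)cc1)O2 | intermediate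
17 | (2R,3R,4R)-3,4-epoxy-6-methoxy-5,7-bis(triisopropylsilyloxy)-2-[4-(triisopropylsilyloxy)phenyl]-4-(trimethylsilyloxy)chroman, epoxide oxygen trans to the 2-aryl group | COc1c(O[Si](C(C)C)(C(C)C)C(C)C)cc2c(c1O[Si](C(C)C)(C(C)C)C(C)C)[C@]3(O[Si](C)(C)C)O[C@@H]3[C@@H](c1ccc(O[Si](C(C)C)(C(C)C)C(C)C)cc1)O2 | intermediate (not isolated)
18 | (2R,3R)-3-hydroxy-6-methoxy-5,7-bis(triisopropylsilyloxy)-2-[4-(triisopropylsilyloxy)phenyl]chroman-4-one | COc1c(O[Si](C(C)C)(C(C)C)C(C)C)cc2c(c1O[Si](C(C)C)(C(C)C)C(C)C)C(=O)[C@H](O)[C@@H](c1ccc(O[Si](C(C)C)(C(C)C)C(C)C)cc1)O2 | intermediate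
19 | (2R,3R)-6-methoxy-4-oxo-5,7-bis(triisopropylsilyloxy)-2-[4-(triisopropylsilyloxy)phenyl]chroman-3-yl acetate | COc1c(O[Si](C(C)C)(C(C)C)C(C)C)cc2c(c1O[Si](C(C)C)(C(C)C)C(C)C)C(=O)[C@H](OC(C)=O)[C@@H](c1ccc(O[Si](C(C)C)(C(C)C)C(C)C)cc1)O2 | intermediate
20 | 6-methoxyaromadendrin 3-O-acetate, (2R,3R)-5,7-dihydroxy-2-(4-hydroxyphenyl)-6-methoxy-4-oxochroman-3-yl acetate | COc1c(O)cc2c(c1O)C(=O)[C@H](OC(C)=O)[C@@H](c1ccc(O)cc1)O2 | target

## Step count and points of risk

Total: 13 steps. Longest linear sequence: 11 steps (steps 1, 2 and 5 to 13, from 1 to 20); steps 3 and 4 form the two-step branch to alcohol 7.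

**Step 9 (key step).** The most likely failure is attack of the carbenoid on the O1 lone pair, followed by [1,2]-migration of the electron-rich benzyl group from the oxonium ylide, since that path closes a five-membered ring. A second weakness is incomplete discrimination between the two enantiotopic benzylic hydrogens by an acceptor-only carbenoid with an early transition state. The fallback leaves carbenoid chemistry and forms the C2–aryl bond instead. It sets out from ketone 12.
- Hydrogenolysis (H2, Pd/C, ethyl acetate) would remove the benzyl group and give 1-[6-hydroxy-3-methoxy-2,4-bis(triisopropylsilyloxy)phenyl]ethanone F1.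
- Condensation with N,N-dimethylformamide dimethyl acetal would give the enaminone (E)-3-(dimethylamino)-1-[6-hydroxy-3-methoxy-2,4-bis(triisopropylsilyloxy)phenyl]prop-2-en-1-one F2.
- Mild acid would cyclise this to 6-methoxy-5,7-bis(triisopropylsilyloxy)chromen-4-one F3.
- Enantioselective conjugate addition of [4-(triisopropylsilyloxy)phenyl]boronic acid F4 would follow. F4 is prepared separately from 4-bromophenol by silylation, bromine–lithium exchange and borylation. The addition would use Pd(OCOCF3)2 and the antipode of 4-tert-butyl-2-(pyridin-2-yl)-4,5-dihydrooxazole that gives the (2S) product, with NH4PF6 and water in 1,2-dichloroethane at 60 °C.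
- The route is rejoined at flavanone 15.

**Step 7.** The aryllithium is flanked by two ortho substituents and may act as a base towards the acidic α-hydrogens of amide 10, so that protonation returns the debrominated ether. Oxygen-to-carbon migration of the neighbouring silyl group is the second possible diversion. The fallback avoids basic organometallics and sets out from bromide 9. Stille coupling with Bu3Sn–C(OEt)=CH2 and Pd(PPh3)4 in toluene at 100 °C would give the enol ether 2-(1-ethoxyethenyl)-4-methoxy-3,5-bis(triisopropylsilyloxy)-1-[[4-(triisopropylsilyloxy)phenyl]methoxy]benzene F5. Hydrolysis with aqueous oxalic acid in THF would return the route to ketone 12.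

**Step 10.** O-silylation of a carbonyl oxygen crowded by the peri 5-silyloxy group may be sluggish. The Lewis acid may also promote ionisation of the O1–C2 bond, assisted by the 4-silyloxyphenyl group, with erosion of the C2 configuration. The fallback changes from soft enolisation and epoxidation to direct hydroxylation of a metal enolate, and it makes no new compound. It sets out from flavanone 15: deprotonation with KN(SiMe3)2 in THF at −78 °C and oxidation of the potassium enolate in place with 2-(phenylsulfonyl)-3-phenyloxaziridine, anti to the aryl group, would lead directly to alcohol 18. Steps 10 and 11 are both bypassed.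

**Step 13.** Fluoride and the liberated phenoxides may be basic enough, despite the buffer, to cause loss or epimerisation of the α-acetoxy group or opening of ring C. Cleavage of the hindered 5-O-silyl group may also lag behind the other two. The fallback reverses the order of deprotection and acylation and sets out from alcohol 18.
- Buffered fluoride would give 6-methoxyaromadendrin F6, (2R,3R)-3,5,7-trihydroxy-2-(4-hydroxyphenyl)-6-methoxychroman-4-one.
- Acetic anhydride in pyridine would give its 3,5,7,4'-tetraacetate F7.
- Ammonium acetate in aqueous methanol at room temperature would cleave the three aryl acetates, which are far more labile than the alkyl acetate, and the route ends at target 20.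

## Further compounds

F1 | step 9 | 1-[6-hydroxy-3-methoxy-2,4-bis(triisopropylsilyloxy)phenyl]ethanone | COc1c(O[Si](C(C)C)(C(C)C)C(C)C)cc(O)c(C(C)=O)c1O[Si](C(C)C)(C(C)C)C(C)C
F2 | step 9 | (E)-3-(dimethylamino)-1-[6-hydroxy-3-methoxy-2,4-bis(triisopropylsilyloxy)phenyl]prop-2-en-1-one | COc1c(O[Si](C(C)C)(C(C)C)C(C)C)cc(O)c(C(=O)/C=C/N(C)C)c1O[Si](C(C)C)(C(C)C)C(C)C
F3 | step 9 | 6-methoxy-5,7-bis(triisopropylsilyloxy)chromen-4-one | COc1c(O[Si](C(C)C)(C(C)C)C(C)C)cc2OC=CC(=O)c2c1O[Si](C(C)C)(C(C)C)C(C)C
F4 | step 9 | [4-(triisopropylsilyloxy)phenyl]boronic acid | OB(O)c1ccc(O[Si](C(C)C)(C(C)C)C(C)C)cc1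
F5 | step 7 | 2-(1-ethoxyethenyl)-4-methoxy-3,5-bis(triisopropylsilyloxy)-1-[[4-(triisopropylsilyloxy)phenyl]methoxy]benzene | COc1c(O[Si](C(C)C)(C(C)C)C(C)C)cc(OCc2ccc(O[Si](C(C)C)(C(C)C)C(C)C)cc2)c(C(=C)OCC)c1O[Si](C(C)C)(C(C)C)C(C)C
F0 | step 10 | none | none
F6 | step 13 | 6-methoxyaromadendrin, (2R,3R)-3,5,7-trihydroxy-2-(4-hydroxyphenyl)-6-methoxychroman-4-one | COc1c(O)cc2c(c1O)C(=O)[C@H](O)[C@@H](c1ccc(O)cc1)O2
F7 | step 13 | 6-methoxyaromadendrin 3,5,7,4'-tetraacetate | COc1c(OC(C)=O)cc2c(c1OC(C)=O)C(=O)[C@H](OC(C)=O)[C@@H](c1ccc(OC(C)=O)cc1)O2
A1 | alternative 1 | 4'-O-benzyl-6-methoxyaromadendrin 3-O-acetate | COc1c(O)cc2c(c1O)C(=O)[C@H](OC(C)=O)[C@@H](c1ccc(OCc3ccccc3)cc1)O2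
A2 | alternative 1 | (2R,3R)-2-[4-(benzyloxy)phenyl]-5-bromo-4-oxo-3,4-dihydro-2H-pyran-3-yl acetate | C1=C(Br)C(=O)[C@H](OC(C)=O)[C@@H](c2ccc(OCc3ccccc3)cc2)O1
A3 | alternative 1 | 1,2-dimethoxy-1,3-bis(trimethylsilyloxy)buta-1,3-diene | C=C(O[Si](C)(C)C)C(OC)=C(OC)O[Si](C)(C)C
A4 | alternative 2 | (2R,3S)-5,7-bis(benzyloxy)-2-[4-(benzyloxy)phenyl]-6-methoxychroman-3-yl acetate | COc1c(OCc2ccccc2)cc2c(c1OCc1ccccc1)C[C@H](OC(C)=O)[C@@H](c1ccc(OCc3ccccc3)cc1)O2
A5 | alternative 2 | 3,5-bis(benzyloxy)-2-(hydroxymethyl)-4-methoxyphenol | COc1c(OCc2ccccc2)cc(O)c(CO)c1OCc1ccccc1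
A6 | alternative 2 | 3,5-bis(benzyloxy)-4-methoxy-6-methylidenecyclohexa-2,4-dien-1-one (ortho-quinone methide) | O=C1C=C(OCc2ccccc2)C(OC)=C(OCc2ccccc2)C1=C
A7 | alternative 2 | (E)-2-[4-(benzyloxy)phenyl]ethenyl acetate | CC(=O)O/C=C/c1ccc(OCc2ccccc2)cc1
A8 | alternative 3 | 5,7-di-O-benzyl-4'-O-benzyloxycarbonyl-6-methoxyaromadendrin 3-O-acetate | COc1c(OCc2ccccc2)cc2c(c1OCc1ccccc1)C(=O)[C@H](OC(C)=O)[C@@H](c1ccc(OC(=O)OCc3ccccc3)cc1)O2
A9 | alternative 3 | (2R,3R)-2-acetoxy-3-[3,5-bis(benzyloxy)-4-methoxyphenoxy]-3-[4-(benzyloxycarbonyloxy)phenyl]propanoic acid | OC(=O)[C@H](OC(C)=O)[C@@H](c1ccc(OC(=O)OCc2ccccc2)cc1)Oc1cc(OCc2ccccc2)c(OC)c(OCc2ccccc2)c1
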